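**Plan**

- Retrosynthetic cuts, in order: the C5–H and C6–H bonds (alkene hydrogenation), the C4a–C5 ring bond (aldol-type cyclodehydration of a C5 ketone onto the pyridone), the C8 O–methyl and C8–H bonds, the C7–C8 bond (Stetter reaction), then the N–O–methyl bond and the ring nitrogen (pyranone-to-pyridone exchange) back to kojic acid.
- Forward order: kojic acid is C-methylated and converted into the N-methoxy-4-pyridone ring first; the C7–C6–C5(octyl) chain is joined to its aldehyde; the carbocycle is closed last and its alkene is reduced.
- Enabling feature: C4a is the only unsubstituted carbon of the pyridone ring and the nucleophilic α-carbon of the vinylogous amide N1–C8a=C4a–C4=O. The C5 ketone hangs from C8a through C8–C7–C6, so C4a and C5 meet in a six-membered transition state, as in the presumed polyketide folding of this alkaloid family.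
- Stereochemistry: C8 (R) comes from Noyori asymmetric transfer hydrogenation of the heteroaryl ketone (catalyst control). C5 (S) comes from hydrogenation of the C5=C6 alkene on the face opposite the pseudoaxial C8 methoxy group (substrate control), which gives the cis 5,8 pattern.

Key step: step 12

Remark: the target SMILES encodes the (5S,8R) isomer, with the octyl chain and the C8 methoxy group cis. Quinolinone numbering (N1, C2, C3, C4, C4a, C5 to C8, C8a) is used for the corresponding atoms of all intermediates. Undec-1-en-3-one is made in two steps from nonanal because a reliable commercial source is not assumed.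

**Route**

Step 1
Reactants: 1 kojic acid
Product: 2 3-hydroxy-2,6-bis(hydroxymethyl)-4H-pyran-4-one
Conditions: 37% aq. HCHO (1.1 equiv), NaOH (1.05 equiv), H2O, rt; then conc. HCl to pH 1
Reagents that add atoms: formaldehyde C=O
Why: Base-mediated hydroxymethylation of the Lederer–Manasse type should occur at C6, the only free position ortho to the enolic hydroxyl of the pyranone, as with phenols.

Step 2
Reactants: 2 3-hydroxy-2,6-bis(hydroxymethyl)-4H-pyran-4-one
Product: 3 3-hydroxy-6-(hydroxymethyl)-2-methyl-4H-pyran-4-one
Conditions: Zn dust, conc. HCl, H2O, 60 °C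
Reagents that add atoms: none
Why: Dissolving-metal reduction (Clemmensen-type) should remove only the hydroxymethyl oxygen ortho to the free enolic hydroxyl, because only that carbinol can ionise to an oxygen-stabilised quinone-methide-like cation, while the remote hydroxymethyl group has no such assistance.

Step 3
Reactants: 3 3-hydroxy-6-(hydroxymethyl)-2-methyl-4H-pyran-4-one
Product: 4 6-(hydroxymethyl)-3-methoxy-2-methyl-4H-pyran-4-one
Conditions: MeI (1.1 equiv), K2CO3, acetone, reflux
Reagents that add atoms: iodomethane CI
Why: Williamson etherification should be selective for the acidic enolic hydroxyl, since carbonate does not deprotonate the primary alcohol.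

Step 4
Reactants: 4 6-(hydroxymethyl)-3-methoxy-2-methyl-4H-pyran-4-one
Product: 5 1-hydroxy-6-(hydroxymethyl)-3-methoxy-2-methylpyridin-4(1H)-one
Conditions: NH2OH·HCl (3 equiv), pyridine, 80 °C
Reagents that add atoms: hydroxylamine hydrochloride Cl.NO
Why: Conjugate addition of hydroxylamine to the 4-pyranone, ring opening and reclosure on nitrogen with loss of water (pyranone-to-pyridone exchange) is the standard entry to 1-hydroxy-4-pyridones from 3-alkoxy-2-methyl-4-pyranones.

Step 5
Reactants: 5 1-hydroxy-6-(hydroxymethyl)-3-methoxy-2-methylpyridin-4(1H)-one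
Product: 6 6-(hydroxymethyl)-1,3-dimethoxy-2-methylpyridin-4(1H)-one
Conditions: MeI (1.2 equiv), K2CO3, DMF, rt
Reagents that add atoms: iodomethane CI
Why: The hydroxamic-acid-like N-hydroxyl is far more acidic than the primary alcohol, and its anion is alkylated on the N-oxide oxygen (Williamson-type O-alkylation) to give the 1-methoxy-4-pyridone.

Step 6
Reactants: 6 6-(hydroxymethyl)-1,3-dimethoxy-2-methylpyridin-4(1H)-one
Product: 7 1,5-dimethoxy-6-methyl-4-oxo-1,4-dihydropyridine-2-carbaldehyde
Conditions: Dess–Martin periodinane, CH2Cl2, 0 °C to rt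
Reagents that add atoms: none
Why: Dess–Martin oxidation should take the primary heteroaryl carbinol to the non-enolisable aldehyde without touching the N–O bond.

Step 7
Reactants: 8 nonanal
Product: 9 undec-1-en-3-ol (racemic)
Conditions: CH2=CHMgBr, THF, −78 to 0 °C; then 1 M HCl
Reagents that add atoms: vinylmagnesium bromide C=C[Mg]Br
Why: Grignard addition to the aldehyde gives the allylic alcohol, whose carbinol center forms as a racemate and is removed in the next step.

Step 8
Reactants: 9 undec-1-en-3-ol (racemic)
Product: 10 undec-1-en-3-one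
Conditions: Dess–Martin periodinane, CH2Cl2, 0 °C
Reagents that add atoms: none
Why: Dess–Martin oxidation under mild, non-basic conditions should give the polymerisation-prone vinyl ketone, which is used directly.

Step 9
Reactants: 7 1,5-dimethoxy-6-methyl-4-oxo-1,4-dihydropyridine-2-carbaldehyde; 10 undec-1-en-3-one
Product: 11 1,3-dimethoxy-2-methyl-6-(4-oxododecanoyl)pyridin-4(1H)-one
Conditions: 3-benzyl-5-(2-hydroxyethyl)-4-methylthiazolium chloride (15 mol%), Et3N (0.5 equiv), 1,4-dioxane, 70 °C
Reagents that add atoms: none
Why: In the Stetter reaction the thiazolylidene converts the electron-poor heteroaryl aldehyde into an acyl anion equivalent that adds 1,4 to the vinyl ketone, forming the C7–C8 bond and the 1,4-diketone in one step.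

Step 10
Reactants: 11 1,3-dimethoxy-2-methyl-6-(4-oxododecanoyl)pyridin-4(1H)-one
Product: 12 6-[(1R)-1-hydroxy-4-oxododecyl]-1,3-dimethoxy-2-methylpyridin-4(1H)-one
Conditions: RuCl[(R,R)-TsDPEN](p-cymene) (1 mol%), HCO2H/Et3N (5:2), CH2Cl2, rt
Reagents that add atoms: none
Why: Noyori asymmetric transfer hydrogenation reduces the heteroaryl ketone and leaves the dialkyl ketone untouched, and the (R,R) ligand should set C8 as R by the aryl/alkyl model of the six-membered hydride-transfer transition state (the enantiomeric catalyst is used if the sense proves reversed).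

Step 11
Reactants: 12 6-[(1R)-1-hydroxy-4-oxododecyl]-1,3-dimethoxy-2-methylpyridin-4(1H)-one
Product: 13 1,3-dimethoxy-6-[(1R)-1-methoxy-4-oxododecyl]-2-methylpyridin-4(1H)-one
Conditions: MeI (excess), Ag2O, MeCN, 40 °C, dark
Reagents that add atoms: iodomethane CI
Why: Purdie methylation etherifies the carbinol under essentially neutral conditions, so the enolisable ketone is spared and the C8 center, whose C–O bond is not broken, keeps its configuration.

Step 12
Reactants: 13 1,3-dimethoxy-6-[(1R)-1-methoxy-4-oxododecyl]-2-methylpyridin-4(1H)-one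
Product: 15 (8R)-1,3,8-trimethoxy-2-methyl-5-octyl-7,8-dihydroquinolin-4(1H)-one, via tertiary carbinol 14 (not isolated)
Conditions: TsOH·H2O (1.5 equiv), toluene, 100 °C, Dean–Stark trap
Reagents that add atoms: none
Why: The acid activates the C5 ketone, and the free pyridone, in equilibrium with its O-protonated form, attacks through C4a, the α-carbon of the vinylogous amide N1–C8a=C4a–C4=O and the only unsubstituted ring carbon, to give carbinol 14, which loses water through the pyridone-stabilised C5 cation to the conjugated C5=C6 alkene; this copies the aldol-type folding by which the polyketide chain of this alkaloid family is presumed to close its carbocycle. The closest known reaction types are the acid-mediated Friedel–Crafts cyclodehydration of aryl-tethered ketones to 1-alkyl-3,4-dihydronaphthalenes and the C3 hydroxyalkylation and Mannich substitution of 4-pyridones and 4-quinolones. The carbocycle closes in the 6-(enolendo)-exo-trig mode, with the C4a=C8a double bond of the nucleophile inside the new ring and the carbonyl oxygen outside it. The C5 carbinol center forms without control and is erased by the dehydration, so the step leaves no new stereocenter, while C8 is neither α to a carbonyl group nor able to ionise next to the electron-poor protonated ring and should keep its configuration. The step needs C–C bond formation at C4a in preference to aldol chemistry of the ketone α-carbons, which is secured by the six-membered transition state and the absence of any other carbonyl acceptor within reach, and it needs the endocyclic alkene, which is the thermodynamic isomer under reversible protonation. A sulfonic acid with a non-nucleophilic counter-ion is chosen so that neither the N-methoxy nor the C-methoxy groups are dealkylated.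

Step 13
Reactants: 15 (8R)-1,3,8-trimethoxy-2-methyl-5-octyl-7,8-dihydroquinolin-4(1H)-one
Product: 16 waltherione K
Conditions: H2 (1 atm), 5% Pd/C, EtOAc, rt, stopped after uptake of one equivalent
Reagents that add atoms: none
Why: Heterogeneous syn-hydrogenation should deliver both hydrogens to the alkene face opposite the C8 methoxy group, which peri strain with the N1 methoxy group holds pseudoaxial on the half-chair, so that H-5 ends up anti and the octyl chain syn to the C8 methoxy group, giving the (5S,8R) product by 1,4-substrate control.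

**Compound list**

1 | kojic acid, 5-hydroxy-2-(hydroxymethyl)-4H-pyran-4-one | OCc1cc(=O)c(O)co1 | starting material
2 | 3-hydroxy-2,6-bis(hydroxymethyl)-4H-pyran-4-one | OCc1cc(=O)c(O)c(CO)o1 | intermediate
3 | 3-hydroxy-6-(hydroxymethyl)-2-methyl-4H-pyran-4-one | OCc1cc(=O)c(O)c(C)o1 | intermediate
4 | 6-(hydroxymethyl)-3-methoxy-2-methyl-4H-pyran-4-one | OCc1cc(=O)c(OC)c(C)o1 | intermediate
5 | 1-hydroxy-6-(hydroxymethyl)-3-methoxy-2-methylpyridin-4(1H)-one | OCc1cc(=O)c(OC)c(C)n1O | intermediate
6 | 6-(hydroxymethyl)-1,3-dimethoxy-2-methylpyridin-4(1H)-one | OCc1cc(=O)c(OC)c(C)n1OC | intermediate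
7 | 1,5-dimethoxy-6-methyl-4-oxo-1,4-dihydropyridine-2-carbaldehyde | O=Cc1cc(=O)c(OC)c(C)n1OC | intermediate
8 | nonanal | CCCCCCCCC=O | starting material
9 | undec-1-en-3-ol (racemic) | CCCCCCCCC(O)C=C | intermediate
10 | undec-1-en-3-one | CCCCCCCCC(=O)C=C | intermediate
11 | 1,3-dimethoxy-2-methyl-6-(4-oxododecanoyl)pyridin-4(1H)-one | CCCCCCCCC(=O)CCC(=O)c1cc(=O)c(OC)c(C)n1OC | intermediate
12 | 6-[(1R)-1-hydroxy-4-oxododecyl]-1,3-dimethoxy-2-methylpyridin-4(1H)-one | CCCCCCCCC(=O)CC[C@@H](O)c1cc(=O)c(OC)c(C)n1OC | intermediate
13 | 1,3-dimethoxy-6-[(1R)-1-methoxy-4-oxododecyl]-2-methylpyridin-4(1H)-one | CCCCCCCCC(=O)CC[C@@H](OC)c1cc(=O)c(OC)c(C)n1OC | intermediate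
14 | (8R)-5-hydroxy-1,3,8-trimethoxy-2-methyl-5-octyl-5,6,7,8-tetrahydroquinolin-4(1H)-one, both C5 epimers | CCCCCCCCC1(O)CC[C@@H](OC)c2c1c(=O)c(OC)c(C)n2OC | intermediate
15 | (8R)-1,3,8-trimethoxy-2-methyl-5-octyl-7,8-dihydroquinolin-4(1H)-one | CCCCCCCCC1=CC[C@@H](OC)c2c1c(=O)c(OC)c(C)n2OC | intermediate
16 | waltherione K, (5S,8R)-1,3,8-trimethoxy-2-methyl-5-octyl-5,6,7,8-tetrahydroquinolin-4(1H)-one | CCCCCCCC[C@H]1CC[C@@H](OC)c2c1c(=O)c(OC)c(C)n2OC | target

**Step count and risks**

Total step count: 13. Longest linear sequence: 11 (steps 1 to 6 and 9 to 13); steps 7 and 8 make the enone.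

The three steps most likely to fail:

1. Step 12. The pyridone may be too weak a carbon nucleophile once it is protonated on O4, so that no C–C bond forms, or prolonged heating in acid may cause loss of methanol across C7–C8 and aromatisation of the carbocycle. The fallback reverses the polarity of C4a. Setting out from 13, electrophilic iodination with N-iodosuccinimide in MeCN at the only free ring position would give 5-iodo-1,3-dimethoxy-6-[(1R)-1-methoxy-4-oxododecyl]-2-methylpyridin-4(1H)-one F1. Iodine–magnesium exchange with iPrMgCl·LiCl in THF at −40 °C should generate the C4a-magnesium species, which adds to the tethered ketone in a Parham-type 6-exo-trig closure to give carbinol 14, now isolated. Dehydration of 14 with the Burgess reagent comes back to the route at 15.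

2. Step 13. Facial discrimination by a single remote pseudoaxial methoxy group (1,4-induction) may be too weak, giving the 5,8-trans isomer as well. The fallback replaces the small methyl ether by a removable bulky group as the control element and moves the methylation to the end. Setting out from 12, silylation with TBDPSCl and imidazole in DMF would give 6-[(1R)-1-{[tert-butyl(diphenyl)silyl]oxy}-4-oxododecyl]-1,3-dimethoxy-2-methylpyridin-4(1H)-one F2. Cyclodehydration under the conditions of step 12 would give (8R)-8-{[tert-butyl(diphenyl)silyl]oxy}-1,3-dimethoxy-2-methyl-5-octyl-7,8-dihydroquinolin-4(1H)-one F3. Hydrogenation over Pd/C, now shielded on one face by the large pseudoaxial silyloxy group, should give (5S,8R)-8-{[tert-butyl(diphenyl)silyl]oxy}-1,3-dimethoxy-2-methyl-5-octyl-5,6,7,8-tetrahydroquinolin-4(1H)-one F4. Desilylation with TBAF in THF would give (5S,8R)-8-hydroxy-1,3-dimethoxy-2-methyl-5-octyl-5,6,7,8-tetrahydroquinolin-4(1H)-one F5, and methylation with NaH and MeI in THF comes back to the route at 16.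

3. Step 11. Etherification of the hindered carbinol may be slow, allowing closure to the five-membered hemiketal and its methylation, or alkylation at the pyridone oxygen. The fallback masks the ketone so that a strong base can be used. Setting out from 12, ketalisation with ethylene glycol and pyridinium p-toluenesulfonate in benzene (Dean–Stark) would give 6-[(1R)-1-hydroxy-3-(2-octyl-1,3-dioxolan-2-yl)propyl]-1,3-dimethoxy-2-methylpyridin-4(1H)-one F6. Methylation of its alkoxide (NaH, MeI, THF, 0 °C) would give 1,3-dimethoxy-6-[(1R)-1-methoxy-3-(2-octyl-1,3-dioxolan-2-yl)propyl]-2-methylpyridin-4(1H)-one F7, and hydrolysis of the ketal with 1 M HCl in THF comes back to the route at 13.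

**Further compounds**

F1 | step 12 | 5-iodo-1,3-dimethoxy-6-[(1R)-1-methoxy-4-oxododecyl]-2-methylpyridin-4(1H)-one | CCCCCCCCC(=O)CC[C@@H](OC)c1c(I)c(=O)c(OC)c(C)n1OC
F2 | step 13 | 6-[(1R)-1-{[tert-butyl(diphenyl)silyl]oxy}-4-oxododecyl]-1,3-dimethoxy-2-methylpyridin-4(1H)-one | CCCCCCCCC(=O)CC[C@@H](O[Si](c1ccccc1)(c1ccccc1)C(C)(C)C)c1cc(=O)c(OC)c(C)n1OC
F3 | step 13 | (8R)-8-{[tert-butyl(diphenyl)silyl]oxy}-1,3-dimethoxy-2-methyl-5-octyl-7,8-dihydroquinolin-4(1H)-one | CCCCCCCCC1=CC[C@@H](O[Si](c3ccccc3)(c3ccccc3)C(C)(C)C)c2c1c(=O)c(OC)c(C)n2OC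
F4 | step 13 | (5S,8R)-8-{[tert-butyl(diphenyl)silyl]oxy}-1,3-dimethoxy-2-methyl-5-octyl-5,6,7,8-tetrahydroquinolin-4(1H)-one | CCCCCCCC[C@H]1CC[C@@H](O[Si](c3ccccc3)(c3ccccc3)C(C)(C)C)c2c1c(=O)c(OC)c(C)n2OC
F5 | step 13 | (5S,8R)-8-hydroxy-1,3-dimethoxy-2-methyl-5-octyl-5,6,7,8-tetrahydroquinolin-4(1H)-one | CCCCCCCC[C@H]1CC[C@@H](O)c2c1c(=O)c(OC)c(C)n2OC
F6 | step 11 | 6-[(1R)-1-hydroxy-3-(2-octyl-1,3-dioxolan-2-yl)propyl]-1,3-dimethoxy-2-methylpyridin-4(1H)-one | CCCCCCCCC1(OCCO1)CC[C@@H](O)c1cc(=O)c(OC)c(C)n1OC
F7 | step 11 | 1,3-dimethoxy-6-[(1R)-1-methoxy-3-(2-octyl-1,3-dioxolan-2-yl)propyl]-2-methylpyridin-4(1H)-one | CCCCCCCCC1(OCCO1)CC[C@@H](OC)c1cc(=O)c(OC)c(C)n1OC
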